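**Retrosynthetic overview**

1. Target 22 comes from global O-demethylation of its tridecamethyl ether 21, which is cut at the ether between ring B C5 and ring C C1 into the ring A–B bromide 11 and the ring C–D–E phenol 20 (Ullmann union).
2. The strategy rests on ring A: a phloroglucinol (OH on C1, C3, C5) whose C2, flanked by two hydroxyls, carries the ether oxygen to ring B. This 1,3,5-oxygen pattern is that of a folded tri-β-carbonyl chain, so ring A is cut at C1–C6 and C3–C4 into aryloxymalonate 5 (C1–C3) and dimethyl 3-oxopentanedioate 6 (C4–C6).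
3. The O–C2 ether of ring A then arises from O-alkylation of ring B phenol 3 with dimethyl chloromalonate, not from an aryl coupling; the bromine of ring B is carried along as the handle for the union.
4. In 20, the D–E ether comes from Chan–Lam arylation of syringaldehyde and the C–D ether from Ullmann coupling with 2-bromo-3,4,5-trimethoxybenzaldehyde; each formyl group is then converted to the next phenol by Baeyer–Villiger oxidation.
5. Rings B, C, D and E are bought as arenes; ring A is the only ring built (step 3), before the fragment union.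

Key step: step 3

Remark: the target has no stereocentre, so nothing stereochemical has to be set; rings are lettered A to E from the 2,4,6-trihydroxyphenyl end to the 3,4,5-trihydroxyphenyl end.

**Route**

Step 1
Reactants: 1 3-bromo-4,5-dimethoxybenzaldehyde
Product: 3 3-bromo-4,5-dimethoxyphenol, via aryl formate 2 (not isolated)
Conditions: mCPBA, CH2Cl2, 0 °C to rt; then K2CO3 (cat.), MeOH, rt
Reagents that add atoms: mCPBA (3-chloroperoxybenzoic acid), O=C(OO)c1cccc(Cl)c1
Why: Baeyer–Villiger oxidation in which the para-methoxy group should favour aryl over hydride migration, the formate being cleaved by methanolysis while the aryl bromide is inert to the peracid.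

Step 2
Reactants: 3 3-bromo-4,5-dimethoxyphenol; 4 dimethyl chloromalonate
Product: 5 dimethyl 2-(3-bromo-4,5-dimethoxyphenoxy)malonate
Conditions: K2CO3, acetone, reflux
Reagents that add atoms: none
Why: Williamson-type SN2 O-alkylation of the phenoxide by the doubly activated chloride, the standard access to 2-aryloxymalonates; one equivalent of 4 should limit a second alkylation of the acidic product.

Step 3
Reactants: 5 dimethyl 2-(3-bromo-4,5-dimethoxyphenoxy)malonate; 6 dimethyl 3-oxopentanedioate
Product: 8 dimethyl 5-(3-bromo-4,5-dimethoxyphenoxy)-2,4,6-trihydroxyisophthalate, via open-chain Claisen triester 7 (not isolated)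
Conditions: NaOMe (2.5 equiv), MeOH, reflux, slow addition of 6; then toluene, 110 °C with removal of MeOH; aq. HCl
Reagents that add atoms: none
Why: The sodium enolate of 6 should attack one ester carbonyl of 5 (Claisen acylation, bond C1–C6 of ring A) to give triester 7, whose second enolate carbon closes on the remaining malonate ester (Dieckmann acylation, 6-exo-trig, bond C3–C4), after which the cyclohexane-1,3,5-trione tautomerises to the aromatic triol. The closest known reaction is the alkoxide-mediated condensation of malonic esters with acetonedicarboxylic esters to phloroglucinoldicarboxylates. No stereocentre is formed. The step needs C- over O-acylation and cross- over self-condensation of 6: enol-lactone (pyranone) formation is reversible under methoxide whereas the ester-stabilised phenoxide of 8 is the thermodynamic sink, slow addition keeps 6 dilute, and the mirror symmetry of both partners leaves no regiochemical choice. The aryl bromide and the methyl ethers of ring B are inert to NaOMe.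

Step 4
Reactants: 8 dimethyl 5-(3-bromo-4,5-dimethoxyphenoxy)-2,4,6-trihydroxyisophthalate
Product: 10 2-(3-bromo-4,5-dimethoxyphenoxy)benzene-1,3,5-triol, via trihydroxyisophthalic diacid 9 (not isolated)
Conditions: KOH (2 M aq.), reflux, argon; then HCl to pH 2, 60 °C
Reagents that add atoms: none
Why: Saponification followed by decarboxylation of a 2,4,6-trihydroxybenzoic acid through its β-keto acid tautomer (ipso-protonation), the classical behaviour of phloroglucinolcarboxylic acids; the diaryl ether, methyl ethers and bromide should not be touched.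

Step 5
Reactants: 10 2-(3-bromo-4,5-dimethoxyphenoxy)benzene-1,3,5-triol
Product: 11 1-bromo-2,3-dimethoxy-5-(2,4,6-trimethoxyphenoxy)benzene
Conditions: Me2SO4, K2CO3, acetone, reflux, argon
Reagents that add atoms: dimethyl sulfate, COS(=O)(=O)OC
Why: Williamson O-methylation in which the hard electrophile and carbonate in acetone should favour O- over C-alkylation of the phloroglucinol nucleus, as in the preparation of 1,3,5-trimethoxybenzene.

Step 6
Reactants: 12 syringaldehyde (4-hydroxy-3,5-dimethoxybenzaldehyde); 13 (3,4,5-trimethoxyphenyl)boronic acid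
Product: 14 3,5-dimethoxy-4-(3,4,5-trimethoxyphenoxy)benzaldehyde
Conditions: Cu(OAc)2 (2 equiv), pyridine, 4 Å molecular sieves, CH2Cl2, air, rt
Reagents that add atoms: none
Why: Chan–Lam coupling, in which aryl transfer from boron to the divalent copper phenoxide and C–O reductive elimination at room temperature tolerate two ortho substituents on an acidic phenol and leave the aldehyde alone.

Step 7
Reactants: 14 3,5-dimethoxy-4-(3,4,5-trimethoxyphenoxy)benzaldehyde
Product: 16 3,5-dimethoxy-4-(3,4,5-trimethoxyphenoxy)phenol, via aryl formate 15 (not isolated)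
Conditions: mCPBA, CH2Cl2, 0 °C to 40 °C; then K2CO3 (cat.), MeOH, rt
Reagents that add atoms: mCPBA (3-chloroperoxybenzoic acid), O=C(OO)c1cccc(Cl)c1
Why: Baeyer–Villiger oxidation of a 4-aryloxybenzaldehyde, where the para-aryloxy oxygen should direct aryl migration to the formate, which methanolysis cleaves to the phenol.

Step 8
Reactants: 16 3,5-dimethoxy-4-(3,4,5-trimethoxyphenoxy)phenol; 17 2-bromo-3,4,5-trimethoxybenzaldehyde
Product: 18 2-[3,5-dimethoxy-4-(3,4,5-trimethoxyphenoxy)phenoxy]-3,4,5-trimethoxybenzaldehyde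
Conditions: CuI (20 mol %), N,N-dimethylglycine·HCl (40 mol %), Cs2CO3, 1,4-dioxane, 100 °C, argon
Reagents that add atoms: none
Why: Ullmann ether synthesis in which the ortho-formyl group activates the C–Br bond towards monovalent copper and the phenol is unhindered, the pattern known from couplings of 2-bromo-3,4,5-trimethoxybenzoyl compounds with phenols.

Step 9
Reactants: 18 2-[3,5-dimethoxy-4-(3,4,5-trimethoxyphenoxy)phenoxy]-3,4,5-trimethoxybenzaldehyde
Product: 20 2-[3,5-dimethoxy-4-(3,4,5-trimethoxyphenoxy)phenoxy]-3,4,5-trimethoxyphenol, via aryl formate 19 (not isolated)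
Conditions: mCPBA, CH2Cl2, 0 °C to rt; then K2CO3 (cat.), MeOH, rt
Reagents that add atoms: mCPBA (3-chloroperoxybenzoic acid), O=C(OO)c1cccc(Cl)c1
Why: Baeyer–Villiger oxidation of a benzaldehyde carrying ortho-aryloxy and para-methoxy donors, which should ensure aryl migration; the product stays masked as its formate until the peracid is consumed.

Step 10
Reactants: 11 1-bromo-2,3-dimethoxy-5-(2,4,6-trimethoxyphenoxy)benzene; 20 2-[3,5-dimethoxy-4-(3,4,5-trimethoxyphenoxy)phenoxy]-3,4,5-trimethoxyphenol
Product: 21 1,2,3-trimethoxy-4-[3,5-dimethoxy-4-(3,4,5-trimethoxyphenoxy)phenoxy]-5-[2,3-dimethoxy-5-(2,4,6-trimethoxyphenoxy)phenoxy]benzene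
Conditions: CuI (30 mol %), N,N-dimethylglycine·HCl (60 mol %), Cs2CO3, 1,4-dioxane, 105 °C, argon
Reagents that add atoms: none
Why: Ligand-accelerated Ullmann diaryl ether coupling, which is established for electron-rich aryl bromides and phenols with one ortho substituent each; 11 holds the only halide and 20 the only free hydroxyl.

Step 11
Reactants: 21 tridecamethyl ether
Product: 22 2-{3-[2-(3,5-dihydroxy-4-(3,4,5-trihydroxyphenoxy)phenoxy)-3,4,5-trihydroxyphenoxy]-4,5-dihydroxyphenoxy}benzene-1,3,5-triol (CNP0228612.0)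
Conditions: BBr3 (excess), CH2Cl2, −78 °C to rt; then H2O, 0 °C, argon
Reagents that add atoms: none
Why: Lewis acid-mediated cleavage of aryl methyl ethers by bromide attack at the methyl carbon; the diaryl ether oxygens carry no sp3 carbon and should stay intact, and the polyphenol is handled under argon.

**Compound list**

1 | 3-bromo-4,5-dimethoxybenzaldehyde | O=Cc1cc(Br)c(OC)c(OC)c1 | starting material
2 | 3-bromo-4,5-dimethoxyphenyl formate | O=COc1cc(Br)c(OC)c(OC)c1 | intermediate
3 | 3-bromo-4,5-dimethoxyphenol | Oc1cc(Br)c(OC)c(OC)c1 | intermediate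
4 | dimethyl chloromalonate | COC(=O)C(Cl)C(=O)OC | starting material
5 | dimethyl 2-(3-bromo-4,5-dimethoxyphenoxy)malonate | COC(=O)C(Oc1cc(Br)c(OC)c(OC)c1)C(=O)OC | intermediate
6 | dimethyl 3-oxopentanedioate | COC(=O)CC(=O)CC(=O)OC | starting material
7 | dimethyl 2-(3-bromo-4,5-dimethoxyphenoxy)-4-(methoxycarbonyl)-3,5-dioxoheptanedioate (open-chain Claisen triester, mixture of stereoisomers and enol forms) | COC(=O)CC(=O)C(C(=O)OC)C(=O)C(Oc1cc(Br)c(OC)c(OC)c1)C(=O)OC | intermediate
8 | dimethyl 5-(3-bromo-4,5-dimethoxyphenoxy)-2,4,6-trihydroxyisophthalate | COC(=O)c1c(O)c(Oc2cc(Br)c(OC)c(OC)c2)c(O)c(C(=O)OC)c1O | intermediate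
9 | 5-(3-bromo-4,5-dimethoxyphenoxy)-2,4,6-trihydroxyisophthalic acid | OC(=O)c1c(O)c(Oc2cc(Br)c(OC)c(OC)c2)c(O)c(C(=O)O)c1O | intermediate
10 | 2-(3-bromo-4,5-dimethoxyphenoxy)benzene-1,3,5-triol | Oc1cc(O)c(Oc2cc(Br)c(OC)c(OC)c2)c(O)c1 | intermediate
11 | 1-bromo-2,3-dimethoxy-5-(2,4,6-trimethoxyphenoxy)benzene | COc1cc(OC)c(Oc2cc(Br)c(OC)c(OC)c2)c(OC)c1 | intermediate
12 | syringaldehyde (4-hydroxy-3,5-dimethoxybenzaldehyde) | COc1cc(C=O)cc(OC)c1O | starting material
13 | (3,4,5-trimethoxyphenyl)boronic acid | COc1cc(B(O)O)cc(OC)c1OC | starting material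
14 | 3,5-dimethoxy-4-(3,4,5-trimethoxyphenoxy)benzaldehyde | COc1cc(C=O)cc(OC)c1Oc1cc(OC)c(OC)c(OC)c1 | intermediate
15 | 3,5-dimethoxy-4-(3,4,5-trimethoxyphenoxy)phenyl formate | COc1cc(OC=O)cc(OC)c1Oc1cc(OC)c(OC)c(OC)c1 | intermediate
16 | 3,5-dimethoxy-4-(3,4,5-trimethoxyphenoxy)phenol | COc1cc(O)cc(OC)c1Oc1cc(OC)c(OC)c(OC)c1 | intermediate
17 | 2-bromo-3,4,5-trimethoxybenzaldehyde | COc1cc(C=O)c(Br)c(OC)c1OC | starting material
18 | 2-[3,5-dimethoxy-4-(3,4,5-trimethoxyphenoxy)phenoxy]-3,4,5-trimethoxybenzaldehyde | COc1cc(C=O)c(Oc2cc(OC)c(Oc3cc(OC)c(OC)c(OC)c3)c(OC)c2)c(OC)c1OC | intermediate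
19 | 2-[3,5-dimethoxy-4-(3,4,5-trimethoxyphenoxy)phenoxy]-3,4,5-trimethoxyphenyl formate | COc1cc(OC=O)c(Oc2cc(OC)c(Oc3cc(OC)c(OC)c(OC)c3)c(OC)c2)c(OC)c1OC | intermediate
20 | 2-[3,5-dimethoxy-4-(3,4,5-trimethoxyphenoxy)phenoxy]-3,4,5-trimethoxyphenol | COc1cc(O)c(Oc2cc(OC)c(Oc3cc(OC)c(OC)c(OC)c3)c(OC)c2)c(OC)c1OC | intermediate
21 | 1,2,3-trimethoxy-4-[3,5-dimethoxy-4-(3,4,5-trimethoxyphenoxy)phenoxy]-5-[2,3-dimethoxy-5-(2,4,6-trimethoxyphenoxy)phenoxy]benzene (tridecamethyl ether of the target) | COc1cc(OC)c(Oc2cc(OC)c(OC)c(Oc3cc(OC)c(OC)c(OC)c3Oc3cc(OC)c(Oc4cc(OC)c(OC)c(OC)c4)c(OC)c3)c2)c(OC)c1 | intermediate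
22 | 2-{3-[2-(3,5-dihydroxy-4-(3,4,5-trihydroxyphenoxy)phenoxy)-3,4,5-trihydroxyphenoxy]-4,5-dihydroxyphenoxy}benzene-1,3,5-triol (CNP0228612.0) | Oc1cc(O)c(Oc2cc(O)c(O)c(Oc3cc(O)c(O)c(O)c3Oc3cc(O)c(Oc4cc(O)c(O)c(O)c4)c(O)c3)c2)c(O)c1 | target

**Step count**

Total: 11 steps. Longest linear sequence: 7 steps (steps 1, 2, 3, 4, 5, 10, 11); the ring C–D–E branch (steps 6–9) joins at step 10.

**Steps most likely to fail**

Step 3 (key step). The ketodiester 6 may condense with itself faster than it acylates the deprotonated, poorly electrophilic malonate, or the sequence may stall after O-acylation. The fallback makes the first C–C bond with an acid chloride and keeps the same two ring bonds. Setting out from malonate 5, one ester is saponified with one equivalent of KOH in MeOH at 0 °C to the half-acid 2-(3-bromo-4,5-dimethoxyphenoxy)-3-methoxy-3-oxopropanoic acid F1. Oxalyl chloride with catalytic DMF in CH2Cl2 converts it into methyl 2-(3-bromo-4,5-dimethoxyphenoxy)-3-chloro-3-oxopropanoate F2. F2 should C-acylate the magnesium enolate of 6 (MgCl2, Et3N, MeCN, 0 °C), the soft-enolisation acylation known for β-keto esters. The fallback comes back to the route at triester 7, now isolated, and NaOMe in MeOH then has to effect only the Dieckmann closure to 8.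

Step 10. Insertion of monovalent copper into the electron-rich, ortho-methoxy C–Br bond of 11 may be slow against a bulky ortho-aryloxy phenoxide, so that protodebromination and oxidation of the phenol take over. The fallback replaces the halide coupling by an oxidative boron coupling at room temperature. Setting out from bromide 11, bromine–lithium exchange (n-BuLi, THF, −78 °C), B(OiPr)3 and acidic work-up should give [2,3-dimethoxy-5-(2,4,6-trimethoxyphenoxy)phenyl]boronic acid F3. Chan–Lam coupling of F3 with phenol 20 (Cu(OAc)2, pyridine, 4 Å molecular sieves, CH2Cl2, air, rt) comes back to the route at 21.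

Step 6. C–O bond formation at the di-ortho-substituted, weakly nucleophilic phenoxide of 12 may be sluggish while the boronic acid is lost to protodeboronation and oxidative self-coupling. The fallback is a metal-free arylation by ligand coupling at trivalent iodine, which is known to tolerate hindered phenols. 5-Iodo-1,2,3-trimethoxybenzene is oxidised with mCPBA and TsOH·H2O in MeCN and trapped with 1,3,5-trimethoxybenzene to give (3,4,5-trimethoxyphenyl)(2,4,6-trimethoxyphenyl)iodonium 4-methylbenzenesulfonate F4. Setting out from 12, treatment with K2CO3 and F4 in MeCN at 60 °C should transfer the 3,4,5-trimethoxyphenyl group, the 2,4,6-trimethoxyphenyl group staying on iodine as the dummy ligand, and comes back to the route at 14.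

**Further compounds**

F1 | step 3 | 2-(3-bromo-4,5-dimethoxyphenoxy)-3-methoxy-3-oxopropanoic acid (racemic) | COC(=O)C(Oc1cc(Br)c(OC)c(OC)c1)C(=O)O
F2 | step 3 | methyl 2-(3-bromo-4,5-dimethoxyphenoxy)-3-chloro-3-oxopropanoate (racemic) | COC(=O)C(Oc1cc(Br)c(OC)c(OC)c1)C(Cl)=O
F3 | step 10 | [2,3-dimethoxy-5-(2,4,6-trimethoxyphenoxy)phenyl]boronic acid | COc1cc(OC)c(Oc2cc(B(O)O)c(OC)c(OC)c2)c(OC)c1
F4 | step 6 | (3,4,5-trimethoxyphenyl)(2,4,6-trimethoxyphenyl)iodonium 4-methylbenzenesulfonate | COc1cc([I+]c2c(OC)cc(OC)cc2OC)cc(OC)c1OC.Cc1ccc(S(=O)(=O)[O-])cc1
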